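The readings stem from a simulated flask on assumed constants.

At early times a flask shows its clock, so the earlier runs are read here for how fast E becomes Z, and the flasks asked about are then reckoned on that clock.

| flask | E | L | temperature | remark | time |
|---|---|---|---|---|---|
| teal | 0.020 M | 0.026 M | −15 °C | run made earlier |  |
| red | 0.020 M | 0.013 M | 0 °C | run made earlier |  |
| grey | 0.020 M | 0.019 M | −15 °C | run made earlier |  |
| zeta | 0.020 M (fed, over 1.0 h) | 0.0260 M | 0 °C | all else is in the flask from the start; the feed brings no volume worth counting | 2.5 h |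
| gamma | 0.020 M | 0.0260 M (fed, over 1.0 h) |  | the addition at −30 °C, then warmed to 0 °C; the feed brings no volume worth counting | 2.5 h |
| beta | 0.020 M | 0.0260 M (in portions, 4, over 1.0 h) | 0 °C | first portion at the start, last at 1.0 h | 2.5 h |
| alpha | 0.020 M | 0.0260 M | 0 °C | everything together at the start | 2.5 h |
- teal (time / h: Z / %): 0.833: 11.6; 2.00: 22.9; 3.00: 35.5
- red (time / h: Z / %): 0.333: 40.6; 0.833: 70.4; 1.50: 88.5; 2.50: 97.3
- grey (time / h: Z / %): 0.667: 10.8; 2.00: 25.1; 3.00: 34.4; 5.00: 52.6

(readings scatter by 1 percentage point)
1. the flask that comes out highest in amount of Z, in percent of the E charged, or "all alike" when all lie within 1.5 percentage points (zeta / gamma / beta / alpha / all alike)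
2. Z at the end, in percent of the E charged, zeta
3. Z at the end, in percent of the E charged, gamma
4. Z at the end, in percent of the E charged, beta
5. Z at the end, in percent of the E charged, alpha
- what was read earlier has a scatter of 1 percentage point, one standard deviation

In the red run at 0 °C, Z reads 70.4% after 0.833 h. If E falls at first order, that reading gives a rate constant k of 1.46 h⁻¹, and from it 0.474 h for τ, the half-life of E at 0 °C, the time in which E falls to half of what stands. Put back into the same run, this k gives 97.4% at 2.50 h, against the reading 97.3%. At −15 °C the teal run with 0.026 M of L and the grey run with 0.019 M of L read 35.5% and 34.4% at 3.00 h, a gap of 1.1 percentage points against a scatter of 1 point per reading, so this reckoning leaves L out.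

So the curve reckoned for alpha on this clock leaves the origin at 0.0292 M h⁻¹, passes half of the charge at τ, and bends over at 0.948 h with 75.0%. By 2.5 h it has run 5.27 τ, which leaves 2.59% of E and puts Z at 97.4%, close under the level of the whole charge. This reckoning treats beta as alpha. For zeta the same clock reckons E at 52.6% when the feed ends, then a fall over 1.50 h to 5.87%. For gamma, with the cold addition counted as no reaction, it reckons 11.2% of E at the end.

The forecast gives 97.4% for alpha, 97.2% for beta, 94.1% for zeta and 88.9% for gamma, and it names alpha: “alpha is never worse”.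

The flasks give 95.7% in beta, 93.3% in alpha, 89.4% in zeta and 84.0% in gamma, so beta stands highest, above alpha by 2.4 points.

    L + X → G (k = 0.125 M⁻¹ min⁻¹, Ea = 51.0 kJ mol⁻¹)
    E → Z (k = 0.0298 min⁻¹, Ea = 88.0 kJ mol⁻¹)
    E + L ⇌ X (K = 16.0 M⁻¹, k = 18.6 M⁻¹ min⁻¹, Ea = 53.0 kJ mol⁻¹, ΔH = −2.00 kJ mol⁻¹)
    (constants at 0 °C)

G, formed from X and L, ends lower in beta, at 1.31% against 3.23% in alpha. The 5.27 τ reckoned for alpha leave 2.59% of E, and alpha holds 2.49% of E beside 0.991% of X. For zeta, τ reckoned 5.87% of E, and zeta holds 5.25% of E, with X at 2.07% and G at 3.28%.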